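**Plan**

1. Retrosynthetic cuts, in order: the C17=C18 olefin of the eight-membered ether (metathesis) and O–C19 (allyl ether); then C8–C14 together with C13–O (cationic closure of ring C with oxygen capture, the oxygen lent by a C17 ketone in a temporary six-membered ring); then C15–C16 ([3,3] shift), which leads back to the 6α-hydroxy labdane (+)-larixol.
2. Forward: rings A and B arrive intact with the C6 oxygen; a Claisen step lengthens the C9 side chain to a 13E olefin carrying a δ-ketone; acid closes ring C and the temporary pyran in one operation; the oxocene is closed last.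
3. Enabling feature: in ring C the methyl-bearing quaternary C8 (B/C junction), the C14 methine and the methyl- and oxygen-bearing C13 stand in a row, with 8-CH3 and 13-CH3 both axial and C13–O and C14–C15 both equatorial. This is the imprint of a tertiary C8 cation adding to an E C13=C14 olefin with anti capture of the C13 cation by oxygen.
4. Stereochemistry: C5, C6, C9 and C10 come from the chiral pool; C8, C13 and C14 from the chair transition state of the key step (trans-decalin template plus olefin geometry); the ring olefin can only be Z inside the eight-membered ring.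
5. Helpers: a pivalate on O6 (put on first, taken off last); the C17 carbonyl oxygen as internal nucleophile, its ring opened by water in the same step, its carbon later becoming the C17 olefin carbon.

Key step: step 3

Remark on the chemistry (assumption): (+)-larixol, the 6α-hydroxy labdane of larch oleoresin that is sold as such and as its 6-acetate, is taken as a commercially available starting material.

Numbering: labdane/cheilanthane numbering throughout. C1–C10 are rings A and B, C11–C14 complete ring C, and C14 carries the chain C15–C16–C17(CH3)=C18–C19; methyls sit on C4 (two), C8, C10, C13 and C17. In larixol, C8 carries the exocyclic methylene C17 and C9 carries CH2CH2C(CH3)(OH)CH=CH2 (C11–C15).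

**Step 1**
Reactants: 1 (+)-larixol, (13S)-labda-8(17),14-diene-6α,13-diol
Product: 2 (13S)-13-hydroxylabda-8(17),14-dien-6α-yl pivalate
Conditions: PivCl (1.5 equiv), DMAP (0.2 equiv), pyridine, 50 °C
Reagents that add atoms: pivaloyl chloride, CC(C)(C)C(=O)Cl
Why: DMAP-catalysed acylation should take the equatorial secondary 6α-OH and leave the tertiary allylic 13-OH untouched, and a pivalate (no α-hydrogen, hindered) is chosen to survive the superacid of step 3 and the potassium alkoxide of step 5; no stereocentre is touched.

**Step 2**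
Reactants: 2 (13S)-13-hydroxylabda-8(17),14-dien-6α-yl pivalate
Product: 4 (13E)-1-[6α-(pivaloyloxy)labda-8(17),13-dien-15-yl]propan-2-one, via allyl isopropenyl ether 3 (not isolated)
Conditions: 2-methoxypropene (10 equiv), H3PO4 (cat.), sealed tube, 125 °C; then Et3N; chromatography on AgNO3-impregnated SiO2
Reagents that add atoms: 2-methoxypropene, COC(C)=C
Why: Saucy–Marbet variant of the Claisen rearrangement, in which acid-catalysed exchange gives allyl isopropenyl ether 3 and its chair [3,3] shift creates the C15–C16 bond, the C13=C14 olefin and the δ-keto terminus; the larger arm on C13 prefers the pseudo-equatorial site, so the 13E isomer should be favoured only modestly and the 13Z isomer is removed on silver-loaded silica, the C13 stereocentre being sacrificed.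

**Step 3**
Reactants: 4 (13E)-1-[6α-(pivaloyloxy)labda-8(17),13-dien-15-yl]propan-2-one
Product: 7 13α-hydroxy-17-oxo-18,19-dinorcheilanthan-6α-yl pivalate (ring C with 8β-CH3, 13β-CH3, 13α-OH, 14α-H; C14 carries CH2CH2C(=O)CH3), via oxocarbenium ion 5 (not isolated), via cyclic enol ether 6 (not isolated)
Conditions: FSO3H (5 equiv), i-PrNO2, −78 °C; Et3N, −78 °C; then 0.5 M HCl (aq)–THF, rt
Reagents that add atoms: water, O
Why: Cation–olefin (polyene-type) cyclization with carbonyl-oxygen termination: protonation of the 8(17)-methylene gives the tertiary C8 cation, C14 of the 13E olefin bonds to it to close ring C, and the tertiary C13 cation so formed is captured by the ketone oxygen to give oxocarbenium ion 5, which Et3N deprotonates to enol ether 6 and dilute acid hydrolyses to 7, so that the net change is addition of water. The closest known reaction types are the superacid cyclization of labda-8(17),13E-dienes to tricyclic isocopalanes and the acid cyclization of geranylacetone or farnesylacetone to fused cyclic enol ethers. Ring C closes in a 6-endo-trig mode with respect to the C13=C14 olefin through a chair transition state, and the temporary oxacycle closes as a six-membered ring by attack of the δ-carbonyl oxygen on C13, the C=O bond lying inside the new ring. C8 is set by the trans-decalin template (9α-H, equatorial C9 side chain), which lets C14 reach the C8 cation only on the α face in the chair that leads to the trans B/C fusion and leaves the new methyl axial and β; C14 is set by the E geometry of the olefin, which puts C15 equatorial (14α-H); C13 is set by anti addition across the olefin, which places oxygen equatorial (α), trans to the new C8–C14 bond, and the methyl axial. The step needs initiation at C8 before any oxygen capture at C13 and no ionization at C6: in the superacid the carbonyl is protonated, which disfavours protonation of the nearby C13=C14 olefin and makes capture of a prematurely formed C13 cation reversible, so that material should drain into the doubly closed ion 5, while the pivalate is 1,3-diequatorial to C8, cannot bridge to the cation and should not ionize at −78 °C.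

**Step 4**
Reactants: 7 13α-hydroxy-17-oxo-18,19-dinorcheilanthan-6α-yl pivalate
Product: 8 13α-hydroxy-19-norcheilanth-17(18)-en-6α-yl pivalate (C14 carries CH2CH2C(CH3)=CH2)
Conditions: Ph3PCH3Br (3.5 equiv), KOtBu (3.2 equiv), THF, 0 °C to 50 °C
Reagents that add atoms: methyltriphenylphosphonium bromide, C[P+](c1ccccc1)(c1ccccc1)c1ccccc1.[Br-]
Why: Wittig methylenation with excess ylide, one equivalent of which is spent on the tertiary OH while the open methyl ketone remains available; the hindered pivalate should not be attacked and no stereocentre lies α to the carbonyl.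

**Step 5**
Reactants: 8 13α-hydroxy-19-norcheilanth-17(18)-en-6α-yl pivalate
Product: 9 13α-(allyloxy)-19-norcheilanth-17(18)-en-6α-yl pivalate
Conditions: KH (1.5 equiv), allyl bromide (3 equiv), n-Bu4NI (cat.), THF, 0 °C to rt
Reagents that add atoms: allyl bromide, C=CCBr
Why: Williamson etherification of the potassium tertiary alkoxide with a reactive allylic halide under iodide catalysis; the pivalate has no enolizable hydrogen and is too hindered for acyl transfer, and C13 keeps its configuration because its C–O bond is not broken.

**Step 6**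
Reactants: 9 13α-(allyloxy)-19-norcheilanth-17(18)-en-6α-yl pivalate
Product: 10 (17Z)-13α,19-epoxycheilanth-17-en-6α-yl pivalate
Conditions: second-generation Grubbs catalyst (H2IMes)(PCy3)Cl2Ru=CHPh (10 mol%), 1,4-benzoquinone (20 mol%), CH2Cl2 (2 mM), 40 °C
Reagents that add atoms: none
Why: Ring-closing olefin metathesis, in which the carbene loads on the monosubstituted allyl ether olefin and closes onto the 1,1-disubstituted olefin with loss of ethene; the trans-diequatorial O and CH2 substituents on C13 and C14 hold the two arms gauche, and the new trisubstituted olefin can only be Z within an eight-membered ring.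

**Step 7**
Reactants: 10 (17Z)-13α,19-epoxycheilanth-17-en-6α-yl pivalate
Product: 11 (17Z)-13α,19-epoxycheilanth-17-en-6α-ol (CNP0179324.1)
Conditions: LiAlH4 (3 equiv), THF, 0 °C to reflux; then H2O
Reagents that add atoms: none
Why: Reductive ester cleavage by hydride at the acyl carbon frees the 6α-OH with retention at C6, the allylic ether and the trisubstituted olefin being inert to LiAlH4.

**Compound list**

1 | (+)-larixol, (13S)-labda-8(17),14-diene-6α,13-diol | C=C[C@@](C)(O)CC[C@@H]1[C@@]2(C)CCCC(C)(C)[C@@H]2[C@@H](O)CC1=C | starting material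
2 | (13S)-13-hydroxylabda-8(17),14-dien-6α-yl pivalate | C=C[C@@](C)(O)CC[C@@H]1[C@@]2(C)CCCC(C)(C)[C@@H]2[C@@H](OC(=O)C(C)(C)C)CC1=C | intermediate
3 | (13S)-13-(prop-1-en-2-yloxy)labda-8(17),14-dien-6α-yl pivalate (allyl isopropenyl ether) | C=C[C@@](C)(OC(C)=C)CC[C@@H]1[C@@]2(C)CCCC(C)(C)[C@@H]2[C@@H](OC(=O)C(C)(C)C)CC1=C | intermediate (not isolated)
4 | (13E)-1-[6α-(pivaloyloxy)labda-8(17),13-dien-15-yl]propan-2-one (C9 side chain CH2CH2C(CH3)=CHCH2CH2C(=O)CH3) | CC(=O)CC/C=C(\C)CC[C@@H]1[C@@]2(C)CCCC(C)(C)[C@@H]2[C@@H](OC(=O)C(C)(C)C)CC1=C | intermediate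
5 | 13α,17-epoxy-6α-(pivaloyloxy)-18,19-dinorcheilanthan-17-ylium fluorosulfonate (cyclic oxocarbenium ion, O bridging C13 and C17) | CC1=[O+][C@@]2(C)CC[C@@H]3[C@@]4(C)CCCC(C)(C)[C@@H]4[C@@H](OC(=O)C(C)(C)C)C[C@@]3(C)[C@@H]2CC1.[O-]S(=O)(=O)F | intermediate (not isolated)
6 | 13α,17-epoxy-18,19-dinorcheilanth-16-en-6α-yl pivalate (cyclic enol ether, dihydropyran trans-fused at C13–C14) | CC1=CC[C@@H]2[C@@](C)(O1)CC[C@@H]1[C@@]3(C)CCCC(C)(C)[C@@H]3[C@@H](OC(=O)C(C)(C)C)C[C@@]21C | intermediate (not isolated)
7 | 13α-hydroxy-17-oxo-18,19-dinorcheilanthan-6α-yl pivalate | O[C@@]1(C)CC[C@@H]2[C@@]3(C)CCCC(C)(C)[C@@H]3[C@@H](OC(=O)C(C)(C)C)C[C@@]2(C)[C@@H]1CCC(C)=O | intermediate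
8 | 13α-hydroxy-19-norcheilanth-17(18)-en-6α-yl pivalate | O[C@@]1(C)CC[C@@H]2[C@@]3(C)CCCC(C)(C)[C@@H]3[C@@H](OC(=O)C(C)(C)C)C[C@@]2(C)[C@@H]1CCC(C)=C | intermediate
9 | 13α-(allyloxy)-19-norcheilanth-17(18)-en-6α-yl pivalate | C=CCO[C@@]1(C)CC[C@@H]2[C@@]3(C)CCCC(C)(C)[C@@H]3[C@@H](OC(=O)C(C)(C)C)C[C@@]2(C)[C@@H]1CCC(C)=C | intermediate
10 | (17Z)-13α,19-epoxycheilanth-17-en-6α-yl pivalate | C/C1=C/CO[C@@]2(C)CC[C@@H]3[C@@]4(C)CCCC(C)(C)[C@@H]4[C@@H](OC(=O)C(C)(C)C)C[C@@]3(C)[C@@H]2CC1 | intermediate
11 | (17Z)-13α,19-epoxycheilanth-17-en-6α-ol, CNP0179324.1 | C/C1=C/CO[C@@]2(C)CC[C@@H]3[C@@]4(C)CCCC(C)(C)[C@@H]4[C@@H](O)C[C@@]3(C)[C@@H]2CC1 | target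

Total step count: 7
Longest linear sequence: 7 steps (1 to 11, fully linear)

**Steps most likely to fail**

Step 3 (key cyclization). What may go wrong: oxygen capture at C13 ahead of C–C bond formation when the 13-olefin is protonated first; loss of a proton from the C8 or C13 cation to olefin isomers; hydride and methyl shifts from the C8 cation when ring closure is slow; ionization of the C6 ester. The fallback sets out from 2 and comes back at 7, and it makes the C–C bond and the C–O bond in separate events. Johnson–Claisen rearrangement of 2 (MeC(OEt)3, cat. EtCO2H, 140 °C, geometric isomers separated as in step 2) gives ethyl (13E)-[6α-(pivaloyloxy)labda-8(17),13-dien-15-yl]acetate F1. Acid cyclization terminated by proton loss (FSO3H, i-PrNO2, −78 °C, or SnCl4, CH2Cl2, −78 °C) should give, under the same chair control of C8 and C14, the tricyclic 12-ene ester F2; the exocyclic olefin isomer serves equally. Mukaiyama hydration (Mn(dpm)3 cat., PhSiH3, O2, i-PrOH) should deliver oxygen to the tertiary C13 radical on the α face, away from the axial 8β-methyl, and the hydroxy ester closes on brief exposure to PPTS to the δ-lactone F3. MeLi (1 equiv, THF, −78 °C) opens the lactone to hydroxy ketone 7.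

Step 2 (chain extension). What may go wrong: poor geometric control in the sigmatropic shift, which leaves much 13Z isomer that would cyclize to the C14 epimer and must be separated. The fallback sets out from 2 and comes back at 4, and it builds the olefin by syn carbometalation of an alkyne, which fixes the geometry. KMnO4 (acetone, MgSO4, 0 °C) degrades the vinyl carbinol of 2 to the methyl ketone F4, the hindered ring methylene reacting more slowly. LiN(i-Pr)2 and ClP(O)(OEt)2, then more LiN(i-Pr)2, convert it to the terminal alkyne F5. Zr-catalysed carboalumination (Me3Al, Cp2ZrCl2 cat., CH2Cl2) followed by I2 gives the E vinyl iodide F6. B-alkyl Suzuki–Miyaura coupling with the 9-BBN adduct of 2-methyl-2-vinyl-1,3-dioxolane (Pd(dppf)Cl2, Cs2CO3, DMF–H2O) gives the dioxolane ketal F7, and PPTS in wet acetone releases 4 as the 13E isomer only.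

Step 6 (oxocene closure). What may go wrong: oligomerization through the allyl ether and olefin migration when the ruthenium carbene fails to engage the 1,1-disubstituted olefin in an eight-membered closure. The fallback sets out from 7 and comes back at 10; it is a relay ring-closing metathesis, so it changes the substrate and the way the carbene reaches C17 but remains a metathesis closure. Wittig reaction of 7 with the ylide from (hex-5-en-1-yl)triphenylphosphonium bromide and KOtBu gives the relay hydroxy diene F8 (olefin geometry irrelevant). O-Allylation as in step 5 gives the relay allyl ether F9. With the same catalyst, loading on the terminal hexenyl olefin, expulsion of cyclopentene and closure of the resulting C17 carbene onto the allyl ether should give 10.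

**Further compounds**

F1 | step 3 | ethyl (13E)-[6α-(pivaloyloxy)labda-8(17),13-dien-15-yl]acetate | CCOC(=O)CC/C=C(\C)CC[C@@H]1[C@@]2(C)CCCC(C)(C)[C@@H]2[C@@H](OC(=O)C(C)(C)C)CC1=C
F2 | step 3 | ethyl 6α-(pivaloyloxy)-18,19-dinorcheilanth-12-en-17-oate | CC1=CC[C@@H]2[C@@]3(C)CCCC(C)(C)[C@@H]3[C@@H](OC(=O)C(C)(C)C)C[C@@]2(C)[C@@H]1CCC(=O)OCC
F3 | step 3 | 6α-(pivaloyloxy)-18,19-dinorcheilanthan-17,13α-olide (δ-lactone) | O=C1O[C@@]2(C)CC[C@@H]3[C@@]4(C)CCCC(C)(C)[C@@H]4[C@@H](OC(=O)C(C)(C)C)C[C@@]3(C)[C@@H]2CC1
F4 | step 2 | 13-oxo-14,15-dinorlabd-8(17)-en-6α-yl pivalate | CC(=O)CC[C@@H]1[C@@]2(C)CCCC(C)(C)[C@@H]2[C@@H](OC(=O)C(C)(C)C)CC1=C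
F5 | step 2 | 15,16-dinorlabd-8(17)-en-13-yn-6α-yl pivalate | C#CCC[C@@H]1[C@@]2(C)CCCC(C)(C)[C@@H]2[C@@H](OC(=O)C(C)(C)C)CC1=C
F6 | step 2 | (13E)-14-iodo-15-norlabda-8(17),13-dien-6α-yl pivalate | I/C=C(\C)CC[C@@H]1[C@@]2(C)CCCC(C)(C)[C@@H]2[C@@H](OC(=O)C(C)(C)C)CC1=C
F7 | step 2 | ethylene ketal of 4 (2-methyl-1,3-dioxolane at the ketone carbon) | CC1(CC/C=C(\C)CC[C@@H]2[C@@]3(C)CCCC(C)(C)[C@@H]3[C@@H](OC(=O)C(C)(C)C)CC2=C)OCCO1
F8 | step 6 | 13α-hydroxy relay diene, C14 chain CH2CH2C(CH3)=CH(CH2)3CH=CH2, 6α-pivalate | O[C@@]1(C)CC[C@@H]2[C@@]3(C)CCCC(C)(C)[C@@H]3[C@@H](OC(=O)C(C)(C)C)C[C@@]2(C)[C@@H]1CCC(C)=CCCCC=C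
F9 | step 6 | 13α-allyl ether of the relay diene, 6α-pivalate | C=CCO[C@@]1(C)CC[C@@H]2[C@@]3(C)CCCC(C)(C)[C@@H]3[C@@H](OC(=O)C(C)(C)C)C[C@@]2(C)[C@@H]1CCC(C)=CCCCC=C
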